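**Strategy.** The furo[3,2-b]pyranone core is all-cis around its oxolane (C2, C3, C3a, C7a). This is the D-gluco pattern of 2,5-anhydro-D-glucitol with C3a inverted. The route therefore keeps the sugar's C2, C3 and C7a and makes the lactone ring by joining the ring oxygen O4 to C3a. The key step is a Mitsunobu lactonisation: the carboxylate of a (Z)-propenoic acid tethered at C7a displaces the activated C3a hydroxyl with inversion, closing the pyranone cis-fused and setting C3a in one operation. The precursor is a seco hydroxy acid with O3 and the C2 arm locked in an acetonide. The acylated side chain is then attached by cross-metathesis.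

Key step: step 4

Remark: 2,5-anhydro-D-glucitol (1) and methyl (R)-lactate (11) are assumed to be catalogue compounds. Ring atoms are numbered as in the target (O1, C2, C3, C3a, O4, C5, C6, C7, C7a).

**Route**

Step 1
Reactants: 1 2,5-anhydro-D-glucitol
Product: 2 2,5-anhydro-1,3-O-isopropylidene-D-glucitol
Conditions: Me2C(OMe)2, TsOH·H2O (cat.), acetone, rt; Et3N
Reagents that add atoms: 2,2-dimethoxypropane COC(C)(C)OC
Why: Thermodynamic acetonide formation should bridge only the cis O1/O3 pair as a six-membered 1,3-dioxane, because the O3/O4 and O4/O6 pairs are trans on the oxolane, so O4 and O6 stay free and no stereocentre is touched.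

Step 2
Reactants: 2 2,5-anhydro-1,3-O-isopropylidene-D-glucitol
Product: 4 methyl (2Z)-4,7-anhydro-2,3-dideoxy-6,8-O-isopropylidene-L-gulo-oct-2-enonate, via hydroxy aldehyde 3 (not isolated)
Conditions: TEMPO (cat.), PhI(OAc)2, CH2Cl2, rt; then solvent exchange, Ph3P=CHCO2Me, MeOH, 0 °C
Reagents that add atoms: methyl (triphenylphosphoranylidene)acetate COC(=O)C=P(c1ccccc1)(c1ccccc1)c1ccccc1
Why: Oxoammonium oxidation (TEMPO/PhI(OAc)2) is selective for the primary alcohol, and the Wittig reaction of the resulting α-alkoxy aldehyde with a stabilised ylide in methanol should favour the (Z)-enoate under neutral conditions that leave the ring stereocentres untouched (minor E isomer removed by chromatography).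

Step 3
Reactants: 4 methyl (2Z)-4,7-anhydro-2,3-dideoxy-6,8-O-isopropylidene-L-gulo-oct-2-enonate
Product: 5 (2Z)-4,7-anhydro-2,3-dideoxy-6,8-O-isopropylidene-L-gulo-oct-2-enonic acid
Conditions: LiOH, THF/H2O, 0 °C to rt; then 0.5 M HCl to pH 4, 0 °C
Reagents that add atoms: lithium hydroxide [Li+].[OH-]
Why: Saponification of the methyl ester should leave the acetonide, the Z-alkene and all stereocentres intact, and would also give 5 if 4 had partly closed to a strained trans-fused lactone.

Step 4
Reactants: 5 (2Z)-4,7-anhydro-2,3-dideoxy-6,8-O-isopropylidene-L-gulo-oct-2-enonic acid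
Product: 7 isopropylidene acetal (bridging O3 and the C2 CH2O group) of (2S,3R,3aR,7aR)-3-hydroxy-2-(hydroxymethyl)-2,3,3a,7a-tetrahydro-5H-furo[3,2-b]pyran-5-one, via alkoxyphosphonium carboxylate 6 (not isolated)
Conditions: PPh3, DIAD, THF (0.01 M, slow addition of 5), 0 °C to rt
Reagents that add atoms: none
Why: PPh3 and DIAD form the betaine, which is protonated by the acid and transfers phosphorus to the C5 hydroxyl of 5 (C3a of the product) to give alkoxyphosphonium carboxylate 6, whose carboxylate oxygen then displaces Ph3P=O at that carbon. The closest known reaction type is the Mitsunobu lactonisation of hydroxy acids. The pyranone ring closes in a 6-exo-tet mode, the (Z)-alkene holding the carboxylate within reach of C3a. C3a is the only new stereocentre and is set by stereospecific SN2 inversion of the D-gluco carbinol, which puts the lactone oxygen on the face of the tether and so gives the cis ring fusion and the all-cis oxolane. The step needs substitution to win over acyl activation (retention) and over elimination: retention would give a strained trans-fused lactone, the hydrogens on C3 and C7a are both syn to the leaving group so no anti-periplanar E2 path exists, and O3 is locked in the acetonide so no epoxide can form.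

Step 5
Reactants: 7 isopropylidene acetal of the lactone diol
Product: 8 (2S,3R,3aR,7aR)-3-hydroxy-2-(hydroxymethyl)-2,3,3a,7a-tetrahydro-5H-furo[3,2-b]pyran-5-one
Conditions: AcOH/H2O (4:1), 40 °C
Reagents that add atoms: none
Why: Acid-catalysed acetal hydrolysis should free O3 and the primary hydroxyl without affecting the unsaturated lactone or any stereocentre.

Step 6
Reactants: 8 (2S,3R,3aR,7aR)-3-hydroxy-2-(hydroxymethyl)-2,3,3a,7a-tetrahydro-5H-furo[3,2-b]pyran-5-one
Product: 9 (2R,3S,3aR,7aR)-3-hydroxy-5-oxo-2,3,3a,7a-tetrahydro-5H-furo[3,2-b]pyran-2-carbaldehyde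
Conditions: TEMPO (cat.), PhI(OAc)2, CH2Cl2, rt; used crude
Reagents that add atoms: none
Why: TEMPO/PhI(OAc)2 oxidation should distinguish the primary from the hindered secondary alcohol and stop at the aldehyde under anhydrous, non-basic conditions that spare the epimerisable C2 centre.

Step 7
Reactants: 9 (2R,3S,3aR,7aR)-3-hydroxy-5-oxo-2,3,3a,7a-tetrahydro-5H-furo[3,2-b]pyran-2-carbaldehyde
Product: 10 (2S,3R,3aR,7aR)-2-ethenyl-3-hydroxy-2,3,3a,7a-tetrahydro-5H-furo[3,2-b]pyran-5-one
Conditions: Zn, CH2Br2, TiCl4, THF/CH2Cl2, 0 °C to rt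
Reagents that add atoms: dibromomethane BrCBr
Why: Takai–Lombardo methylenation converts aldehydes into terminal alkenes under non-basic conditions that tolerate lactones and free hydroxyls, so C2 should not epimerise and the C3 hydroxyl should not eliminate.

Step 8
Reactants: 11 methyl (R)-lactate
Product: 12 methyl (R)-2-[(tert-butyldimethylsilyl)oxy]propanoate
Conditions: TBSCl, imidazole, DMF, rt
Reagents that add atoms: tert-butyldimethylsilyl chloride CC(C)(C)[Si](C)(C)Cl
Why: Standard silylation of the secondary alcohol, with no effect on the stereocentre.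

Step 9
Reactants: 12 methyl (R)-2-[(tert-butyldimethylsilyl)oxy]propanoate
Product: 14 (3S,4R)-4-[(tert-butyldimethylsilyl)oxy]pent-1-en-3-ol, via silyloxy aldehyde 13 (not isolated)
Conditions: iBu2AlH, CH2Cl2, −78 °C; then CH2=CHMgBr, THF, −78 to 0 °C; aq. Rochelle salt
Reagents that add atoms: vinylmagnesium bromide C=C[Mg]Br
Why: Partial ester reduction to the aldehyde (held as its aluminium hemiacetal) followed by Grignard addition in the same flask, in which the non-chelating silyloxy group should direct Felkin–Anh attack and set the new (3S) carbinol anti to C4 (minor syn isomer removed by chromatography).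

Step 10
Reactants: 14 (3S,4R)-4-[(tert-butyldimethylsilyl)oxy]pent-1-en-3-ol
Product: 15 (3S,4R)-4-[(tert-butyldimethylsilyl)oxy]pent-1-en-3-yl benzoate
Conditions: BzCl, pyridine, DMAP (cat.), CH2Cl2, 0 °C to rt
Reagents that add atoms: benzoyl chloride O=C(Cl)c1ccccc1
Why: DMAP-catalysed O-acylation of the allylic alcohol proceeds with retention at the carbinol carbon.

Step 11
Reactants: 15 (3S,4R)-4-[(tert-butyldimethylsilyl)oxy]pent-1-en-3-yl benzoate
Product: 16 (3S,4R)-4-hydroxypent-1-en-3-yl benzoate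
Conditions: HF·pyridine, THF/pyridine, 0 °C to rt
Reagents that add atoms: none
Why: Acidic fluoride desilylation should remove the silyl ether without the basic conditions that promote 1,2-benzoate migration.

Step 12
Reactants: 16 (3S,4R)-4-hydroxypent-1-en-3-yl benzoate
Product: 17 (2R,3S)-3-(benzoyloxy)pent-4-en-2-yl acetate
Conditions: Ac2O, pyridine, DMAP (cat.), CH2Cl2, 0 °C
Reagents that add atoms: acetic anhydride CC(=O)OC(C)=O
Why: DMAP-catalysed acetylation of the free secondary alcohol, run directly after step 11 so that the benzoate has no opportunity to migrate.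

Step 13
Reactants: 10 (2S,3R,3aR,7aR)-2-ethenyl-3-hydroxy-2,3,3a,7a-tetrahydro-5H-furo[3,2-b]pyran-5-one; 17 (2R,3S)-3-(benzoyloxy)pent-4-en-2-yl acetate
Product: 18 (2R,3S,4E)-3-(benzoyloxy)-5-[(2S,3R,3aR,7aR)-3-hydroxy-5-oxo-2,3,3a,7a-tetrahydro-5H-furo[3,2-b]pyran-2-yl]pent-4-en-2-yl acetate (target)
Conditions: 17 (4 equiv), second-generation Hoveyda–Grubbs catalyst RuCl2(=CH-C6H4-2-OiPr)(H2IMes) (10 mol %), CH2Cl2, 40 °C
Reagents that add atoms: none
Why: Olefin cross-metathesis of two terminal alkenes, each slow to homodimerise because of its allylic oxygen, should give the (E)-disubstituted alkene under thermodynamic control while the conjugated ring alkene of the lactone stays inert and no stereocentre is touched.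

**Compound list**

1 | 2,5-anhydro-D-glucitol, (2R,3S,4S,5S)-2,5-bis(hydroxymethyl)oxolane-3,4-diol | OC[C@@H]1O[C@H](CO)[C@@H](O)[C@@H]1O | starting material
2 | 2,5-anhydro-1,3-O-isopropylidene-D-glucitol | CC1(C)OC[C@@H]2O[C@H](CO)[C@@H](O)[C@@H]2O1 | intermediate
3 | 2,5-anhydro-4,6-O-isopropylidene-L-gulose (C6 aldehyde of 2) | CC1(C)OC[C@@H]2O[C@H](C=O)[C@@H](O)[C@@H]2O1 | intermediate (not isolated)
4 | methyl (2Z)-4,7-anhydro-2,3-dideoxy-6,8-O-isopropylidene-L-gulo-oct-2-enonate | CC1(C)OC[C@@H]2O[C@H](/C=C\C(=O)OC)[C@@H](O)[C@@H]2O1 | intermediate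
5 | (2Z)-4,7-anhydro-2,3-dideoxy-6,8-O-isopropylidene-L-gulo-oct-2-enonic acid | CC1(C)OC[C@@H]2O[C@H](/C=C\C(=O)O)[C@@H](O)[C@@H]2O1 | intermediate
6 | O5-triphenylphosphonio carboxylate zwitterion of 5 | CC1(C)OC[C@@H]2O[C@H](/C=C\C(=O)[O-])[C@@H](O[P+](c3ccccc3)(c3ccccc3)c3ccccc3)[C@@H]2O1 | intermediate (not isolated)
7 | isopropylidene acetal (O3 and C2 CH2O) of lactone diol 8 | CC1(C)OC[C@@H]2O[C@@H]3C=CC(=O)O[C@@H]3[C@@H]2O1 | intermediate
8 | (2S,3R,3aR,7aR)-3-hydroxy-2-(hydroxymethyl)-2,3,3a,7a-tetrahydro-5H-furo[3,2-b]pyran-5-one | OC[C@@H]1O[C@@H]2C=CC(=O)O[C@@H]2[C@@H]1O | intermediate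
9 | (2R,3S,3aR,7aR)-3-hydroxy-5-oxo-2,3,3a,7a-tetrahydro-5H-furo[3,2-b]pyran-2-carbaldehyde | O=C[C@@H]1O[C@@H]2C=CC(=O)O[C@@H]2[C@@H]1O | intermediate
10 | (2S,3R,3aR,7aR)-2-ethenyl-3-hydroxy-2,3,3a,7a-tetrahydro-5H-furo[3,2-b]pyran-5-one | C=C[C@@H]1O[C@@H]2C=CC(=O)O[C@@H]2[C@@H]1O | intermediate
11 | methyl (R)-lactate | C[C@@H](O)C(=O)OC | starting material
12 | methyl (R)-2-[(tert-butyldimethylsilyl)oxy]propanoate | C[C@@H](O[Si](C)(C)C(C)(C)C)C(=O)OC | intermediate
13 | (R)-2-[(tert-butyldimethylsilyl)oxy]propanal | C[C@@H](O[Si](C)(C)C(C)(C)C)C=O | intermediate (not isolated)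
14 | (3S,4R)-4-[(tert-butyldimethylsilyl)oxy]pent-1-en-3-ol | C[C@@H](O[Si](C)(C)C(C)(C)C)[C@@H](O)C=C | intermediate
15 | (3S,4R)-4-[(tert-butyldimethylsilyl)oxy]pent-1-en-3-yl benzoate | C[C@@H](O[Si](C)(C)C(C)(C)C)[C@@H](OC(=O)c1ccccc1)C=C | intermediate
16 | (3S,4R)-4-hydroxypent-1-en-3-yl benzoate | C[C@@H](O)[C@@H](OC(=O)c1ccccc1)C=C | intermediate
17 | (2R,3S)-3-(benzoyloxy)pent-4-en-2-yl acetate | CC(=O)O[C@H](C)[C@H](C=C)OC(=O)c1ccccc1 | intermediate
18 | (2R,3S,4E)-3-(benzoyloxy)-5-[(2S,3R,3aR,7aR)-3-hydroxy-5-oxo-2,3,3a,7a-tetrahydro-5H-furo[3,2-b]pyran-2-yl]pent-4-en-2-yl acetate | CC(=O)O[C@H](C)[C@H](/C=C/[C@@H]1O[C@@H]2C=CC(=O)O[C@@H]2[C@@H]1O)OC(=O)c1ccccc1 | target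

**Totals.** Total step count: 13. Longest linear sequence: 8 steps (steps 1 to 7, then step 13).

**Steps most likely to fail**

Step 13 (cross-metathesis). The risk is slow productive metathesis between two alkenes that both carry an allylic oxygen, so that homodimerisation of 17 and catalyst decay take over. The fallback sets out from aldehyde 9 and returns at 18; it builds the side chain by carbonyl olefination and stepwise acylation. (R)-2-Acetoxypropanoyl chloride and two equivalents of Ph3P=CH2 give the keto ylide (2R)-3-oxo-4-(triphenyl-λ5-phosphanylidene)butan-2-yl acetate F1. Its base-free Wittig reaction with 9 (CH2Cl2, rt) gives the (E)-enone F2. The C3 hydroxyl is masked (Et3SiOTf, 2,6-lutidine) as the triethylsilyl ether of the enone F3. Corey–Bakshi–Shibata reduction (oxazaborolidine antipode chosen to deliver the (S)-carbinol, catecholborane, −78 °C) gives the allylic alcohol F4. Benzoylation (BzCl, pyridine, 0 °C) gives the 3-O-triethylsilyl ether of the target F5, and HF·pyridine then frees the C3 hydroxyl to give 18.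

Step 4 (Mitsunobu lactonisation). The risk is that the intramolecular SN2 attack, which must come from the oxolane face that also carries O3, is too slow, so that acyl activation and intermolecular esterification consume the acid. The fallback sets out from hydroxy ester 4 and returns at 7; it separates activation from displacement. Mesylation (MsCl, Et3N, CH2Cl2, 0 °C) gives the 5-O-methanesulfonate of ester 4 F6. Neutral ester cleavage (Me3SnOH, 1,2-dichloroethane, 70 °C) gives the mesyloxy acid F7. Its caesium carboxylate (Cs2CO3, DMF, 50 °C) then displaces the sulfonate with the same inversion to give 7.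

Step 7 (methylenation). The risk is epimerisation at C2 or β-elimination of the C3 hydroxyl in the α-alkoxy-β-hydroxy aldehyde, together with incomplete methylene transfer. The fallback sets out from aldehyde 9 and returns at 10; it uses addition followed by elimination. Chemoselective addition of Me3SiCH2MgCl/CeCl3 (THF, −78 °C) gives the β-hydroxysilane adduct of 9 F8 as a mixture of carbinol epimers, and acid-promoted Peterson elimination (BF3·OEt2, CH2Cl2, 0 °C) gives 10.

Further compounds
F1 | step 13 | (2R)-3-oxo-4-(triphenyl-λ5-phosphanylidene)butan-2-yl acetate | CC(=O)O[C@H](C)C(=O)C=P(c1ccccc1)(c1ccccc1)c1ccccc1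
F2 | step 13 | (2R,4E)-5-[(2S,3R,3aR,7aR)-3-hydroxy-5-oxo-2,3,3a,7a-tetrahydro-5H-furo[3,2-b]pyran-2-yl]-3-oxopent-4-en-2-yl acetate | CC(=O)O[C@H](C)C(=O)/C=C/[C@@H]1O[C@@H]2C=CC(=O)O[C@@H]2[C@@H]1O
F3 | step 13 | 3-O-triethylsilyl ether of enone F2 | CC(=O)O[C@H](C)C(=O)/C=C/[C@@H]1O[C@@H]2C=CC(=O)O[C@@H]2[C@@H]1O[Si](CC)(CC)CC
F4 | step 13 | (S)-allylic alcohol from F3 (3-O-triethylsilyl, debenzoyl analogue of 18) | CC(=O)O[C@H](C)[C@@H](O)/C=C/[C@@H]1O[C@@H]2C=CC(=O)O[C@@H]2[C@@H]1O[Si](CC)(CC)CC
F5 | step 13 | 3-O-triethylsilyl ether of 18 | CC(=O)O[C@H](C)[C@H](/C=C/[C@@H]1O[C@@H]2C=CC(=O)O[C@@H]2[C@@H]1O[Si](CC)(CC)CC)OC(=O)c1ccccc1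
F6 | step 4 | methyl (2Z)-4,7-anhydro-2,3-dideoxy-6,8-O-isopropylidene-5-O-methylsulfonyl-L-gulo-oct-2-enonate | CC1(C)OC[C@@H]2O[C@H](/C=C\C(=O)OC)[C@@H](OS(C)(=O)=O)[C@@H]2O1
F7 | step 4 | (2Z)-4,7-anhydro-2,3-dideoxy-6,8-O-isopropylidene-5-O-methylsulfonyl-L-gulo-oct-2-enonic acid | CC1(C)OC[C@@H]2O[C@H](/C=C\C(=O)O)[C@@H](OS(C)(=O)=O)[C@@H]2O1
F8 | step 7 | 3-hydroxy-2-[1-hydroxy-2-(trimethylsilyl)ethyl]-2,3,3a,7a-tetrahydro-5H-furo[3,2-b]pyran-5-one (ring configuration as in 9, carbinol epimers) | C[Si](C)(C)CC(O)[C@@H]1O[C@@H]2C=CC(=O)O[C@@H]2[C@@H]1O
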